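Amounts first, since a quick number was asked for: of the starting complex charged to south-east, the very flask in question, 44.5% stands at 50.0 min and 14.4% at 600 min, so the natural logarithm of charged over left goes from 0.810 to 1.94.

common to all: starting complex 0.050 M; incoming ligand 0.125 M
- south-east: the very flask that is asked about, followed so far
- flask: time 12 h

south-east run (percent of the starting complex charged)

| time / min | complex with two exchanged / % | starting complex / % |
|---|---|---|
| 50.0 | 29.3 | 44.5 |
| 150 | 52.1 | 25.4 |
| 240 | 59.9 | 20.3 |
| 360 | 63.0 | 17.6 |
| 600 | 67.3 | 14.4 |

(standard deviation of a reading: 1 percentage point)

- complex with two exchanged that was removed still counts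
- reactions considered so far: 2 incoming ligand -> self-condensation product; starting complex + incoming ligand -> leaving ligand + complex with one exchanged; complex with one exchanged -> decomposed reagent; complex with one exchanged + incoming ligand -> leaving ligand + complex with two exchanged
- additions bring no volume worth counting

- alder: change nothing and wait 4.0 h more
- elm: at 12 h add starting complex, 50.0% of the amount charged, then wait 4.0 h
- cedar: at 12 h add incoming ligand, 50.0% of the amount charged, then wait 4.0 h
- oak: at 12 h take out 90% of the complex with two exchanged then present, then wait 4.0 h

- complex with two exchanged, in percent of the starting complex first charged, at 12 h
- what to do for the largest gain in complex with two exchanged; "none" if nothing gains more than 2 percentage points (alder / elm / cedar / oak / none)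
- complex with two exchanged present, with what was taken out counted in, in percent of the starting complex first charged, after cedar
- complex with two exchanged present, with what was taken out counted in, in percent of the starting complex first charged, after oak

Call that logarithm the exposure E. In this flask it is a pseudo-first-order rate constant summed over time, and it climbs at a rate in step with the incoming ligand present.

The hunch of a stall passes the test. As read from the south-east readings, E climbs at 0.0162 min⁻¹ over the first interval and 8.36 × 10⁻⁴ min⁻¹ over the last, so incoming ligand over the last interval averages near 5.16% of its level over the first.

Carrying the last rate on to 12 h gives E = 2.04, an estimate on the high side while the rate keeps falling, and so about 13.0% of the starting complex left. Complex with two exchanged rose 22 percentage points per unit of E over the later readings, which gives 69.5% for now.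

Taking exposure as proportional to ligand charged, cedar adds 1.02, while alder and oak, at the last rate, add 0.201. Cedar then reaches about 77.8%, counting the starting complex that reacts.

The forecast reads 68.8% (67.5% to 70.5%), chooses cedar, and gives 80% after cedar (75% to 85%) and 70.8% after oak (69% to 74%): “The reaction is stalling because the ligand is running out.” This reckoning stands 0.70 points higher for now and lower for cedar.

The flask gives 67.0%, and the best choice is cedar, which gains 14 points and reaches 81.2%; oak reaches 67.6%.

    2 incoming ligand → self-condensation product (k = 8.80 × 10⁻⁴ L mol⁻¹ s⁻¹)
    starting complex + incoming ligand → leaving ligand + complex with one exchanged (k = 0.00340 L mol⁻¹ s⁻¹)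
    complex with one exchanged → decomposed reagent (k = 2.20 × 10⁻⁵ s⁻¹)
    complex with one exchanged + incoming ligand → leaving ligand + complex with two exchanged (k = 0.00620 L mol⁻¹ s⁻¹)

At 720 min the flask holds 13.5% of its starting complex, an exposure of 2.00 against the 2.04 reckoned, with incoming ligand, the limiting reagent, at 1.19% of its charge. The neighbouring flask is charged with 0.31 M of incoming ligand, 2.48 times as much. Proportion gives it an exposure of 5.05, hence 0.641% of starting complex left. At 720 min that neighbour holds 0.92%, an exposure of 4.69, and 94.0% of complex with two exchanged.

(The numbers in the tables are calculated for an exercise; scatter was added.)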